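**Retrosynthetic overview**

- The strategy rests on the 4-hydroxy-3,5-dimethoxyphenyl ring C on C2 of the 2,3-dihydrobenzofuran. C2 is the exocyclic carbon of a latent p-quinone methide and O1 is a phenol oxygen on C7a of ring A, so the O1–C2 bond of ring B is disconnected.
- Rings A and C are bought (methyl vanillate, syringaldehyde). Ring B is the only ring made, and it is made last: anodic oxidation of bisphenol 20 gives quinone methide 21, which closes by 5-exo oxa-1,6-addition.
- C3 is set before that. The C2–C3 bond comes from Evans alkylation of the ring A arylacetyl imide 15 (Claisen rearrangement, ozonolysis, Pinnick oxidation) with the ring C benzyl bromide 4; C2 then follows from C3 (trans).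
- The C5 ester is the handle for the side chain: reduction, MnO2 oxidation, Horner–Wadsworth–Emmons olefination, reduction, then removal of both silyl groups.

Key step: step 14

Remark on the chemistry: CIP analysis of the target SMILES gives C2 = S and C3 = R, with the ring C aryl group and the hydroxymethyl group trans on ring B and an E side-chain alkene; the route is planned for this isomer.

**Route**

Step 1
Reactants: 1 syringaldehyde
Product: 2 4-(benzyloxy)-3,5-dimethoxybenzaldehyde
Conditions: BnBr, K2CO3, DMF, 60 °C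
Reagents that add atoms: benzyl bromide, BrCc1ccccc1
Why: Williamson ether synthesis, in which the phenoxide of 1 is alkylated by benzyl bromide while the aldehyde is inert to K2CO3.

Step 2
Reactants: 2 4-(benzyloxy)-3,5-dimethoxybenzaldehyde
Product: 3 [4-(benzyloxy)-3,5-dimethoxyphenyl]methanol
Conditions: NaBH4, MeOH, 0 °C
Reagents that add atoms: none
Why: Borohydride reduction of an aryl aldehyde, which leaves the benzyl and methyl ethers untouched.

Step 3
Reactants: 3 [4-(benzyloxy)-3,5-dimethoxyphenyl]methanol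
Product: 4 4-(benzyloxy)-3,5-dimethoxybenzyl bromide
Conditions: PBr3, Et2O, 0 °C
Reagents that add atoms: phosphorus tribromide, BrP(Br)Br
Why: Bromination of a benzylic alcohol with PBr3 through a phosphite ester and bromide displacement, giving a labile electron-rich bromide that should be used at once in step 10.

Step 4
Reactants: 5 methyl vanillate
Product: 6 methyl 4-(allyloxy)-3-methoxybenzoate
Conditions: allyl bromide, K2CO3, acetone, reflux
Reagents that add atoms: allyl bromide, C=CCBr
Why: Williamson O-allylation of the phenol, with the methyl ester stable to K2CO3 in acetone.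

Step 5
Reactants: 6 methyl 4-(allyloxy)-3-methoxybenzoate
Product: 8 methyl 3-allyl-4-hydroxy-5-methoxybenzoate, via ortho-dienone 7 (not isolated)
Conditions: N,N-diethylaniline, 200 °C, argon
Reagents that add atoms: none
Why: Aromatic Claisen rearrangement, a [3,3]-sigmatropic shift to the only free ortho position (the other bears the methoxy group), followed by tautomerisation of dienone 7 to the phenol.

Step 6
Reactants: 8 methyl 3-allyl-4-hydroxy-5-methoxybenzoate
Product: 9 methyl 3-allyl-4-(benzyloxy)-5-methoxybenzoate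
Conditions: BnBr, K2CO3, DMF, 60 °C
Reagents that add atoms: benzyl bromide, BrCc1ccccc1
Why: Williamson benzylation masks the ring A phenol during the enolate chemistry, and this benzyl group is later removed together with that of ring C.

Step 7
Reactants: 9 methyl 3-allyl-4-(benzyloxy)-5-methoxybenzoate
Product: 11 methyl 4-(benzyloxy)-3-methoxy-5-(2-oxoethyl)benzoate, via secondary ozonide 10 (not isolated)
Conditions: O3, CH2Cl2, −78 °C; then PPh3, −78 °C to rt
Reagents that add atoms: ozone, [O-][O+]=O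
Why: Ozonolysis with reductive work-up, in which the terminal alkene reacts far faster with ozone than the ester-deactivated arene and PPh3 reduces ozonide 10 to the arylacetaldehyde, which should be used crude.

Step 8
Reactants: 11 methyl 4-(benzyloxy)-3-methoxy-5-(2-oxoethyl)benzoate
Product: 12 2-[2-(benzyloxy)-3-methoxy-5-(methoxycarbonyl)phenyl]acetic acid
Conditions: NaClO2, NaH2PO4, 2-methyl-2-butene, tBuOH/H2O, 0 °C to rt
Reagents that add atoms: sodium chlorite, [Na+].[O-]Cl=O
Why: Pinnick oxidation of the aldehyde by chlorous acid, with 2-methyl-2-butene as HOCl scavenger so that the electron-rich ring is not chlorinated.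

Step 9
Reactants: 12 2-[2-(benzyloxy)-3-methoxy-5-(methoxycarbonyl)phenyl]acetic acid; 13 (R)-4-benzyl-2-oxazolidinone
Product: 15 (4R)-4-benzyl-3-{2-[2-(benzyloxy)-3-methoxy-5-(methoxycarbonyl)phenyl]acetyl}-1,3-oxazolidin-2-one, via mixed pivalic anhydride 14 (not isolated)
Conditions: PivCl, Et3N, THF, −20 °C; then 13, LiCl, rt
Reagents that add atoms: none
Why: N-Acylation of the oxazolidinone through the mixed pivalic anhydride (LiCl and Et3N method), in which the nucleophile attacks the unhindered arylacetyl carbonyl and not the pivaloyl carbonyl.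

Step 10
Reactants: 15 (4R)-4-benzyl-3-{2-[2-(benzyloxy)-3-methoxy-5-(methoxycarbonyl)phenyl]acetyl}-1,3-oxazolidin-2-one; 4 4-(benzyloxy)-3,5-dimethoxybenzyl bromide
Product: 17 (4R)-4-benzyl-3-{(2R)-2-[2-(benzyloxy)-3-methoxy-5-(methoxycarbonyl)phenyl]-3-[4-(benzyloxy)-3,5-dimethoxyphenyl]propanoyl}-1,3-oxazolidin-2-one, via sodium Z-enolate 16 (not isolated)
Conditions: NaN(SiMe3)2, THF, −78 °C; then 4, −78 to −40 °C
Reagents that add atoms: none
Why: Evans asymmetric alkylation, in which the sodium-chelated Z-enolate 16 is shielded on one face by the benzyl group of the R auxiliary, so that bromide 4 adds by SN2 to the opposite face and sets the future C3 with the R configuration.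

Step 11
Reactants: 17 (4R)-4-benzyl-3-{(2R)-2-[2-(benzyloxy)-3-methoxy-5-(methoxycarbonyl)phenyl]-3-[4-(benzyloxy)-3,5-dimethoxyphenyl]propanoyl}-1,3-oxazolidin-2-one
Product: 18 methyl 4-(benzyloxy)-3-{(2R)-1-[4-(benzyloxy)-3,5-dimethoxyphenyl]-3-hydroxypropan-2-yl}-5-methoxybenzoate
Conditions: LiBH4, MeOH (one equivalent), THF, 0 °C
Reagents that add atoms: none
Why: Reductive cleavage of the N-acyl oxazolidinone with LiBH4, in which the carbamate-activated imide carbonyl should be reduced much faster at 0 °C than the aryl methyl ester and the auxiliary is released without touching the stereocentre.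

Step 12
Reactants: 18 methyl 4-(benzyloxy)-3-{(2R)-1-[4-(benzyloxy)-3,5-dimethoxyphenyl]-3-hydroxypropan-2-yl}-5-methoxybenzoate
Product: 19 methyl 4-(benzyloxy)-3-{(2R)-1-[4-(benzyloxy)-3,5-dimethoxyphenyl]-3-[(tert-butyldimethylsilyl)oxy]propan-2-yl}-5-methoxybenzoate
Conditions: TBSCl, imidazole, DMF, rt
Reagents that add atoms: tert-butyldimethylsilyl chloride, CC(C)(C)[Si](C)(C)Cl
Why: Silylation of the primary alcohol with a silyl chloride and imidazole, which protects this oxygen during the oxidation and adds bulk next to C3.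

Step 13
Reactants: 19 methyl 4-(benzyloxy)-3-{(2R)-1-[4-(benzyloxy)-3,5-dimethoxyphenyl]-3-[(tert-butyldimethylsilyl)oxy]propan-2-yl}-5-methoxybenzoate
Product: 20 methyl 3-{(2R)-1-[(tert-butyldimethylsilyl)oxy]-3-(4-hydroxy-3,5-dimethoxyphenyl)propan-2-yl}-4-hydroxy-5-methoxybenzoate
Conditions: H2 (1 atm), 10% Pd/C, EtOAc, rt
Reagents that add atoms: none
Why: Hydrogenolysis of both aryl benzyl ethers over palladium in a neutral aprotic solvent, conditions under which the silyl ether, the ester and the stereocentre are stable.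

Step 14
Reactants: 20 methyl 3-{(2R)-1-[(tert-butyldimethylsilyl)oxy]-3-(4-hydroxy-3,5-dimethoxyphenyl)propan-2-yl}-4-hydroxy-5-methoxybenzoate
Product: 22 methyl (2S,3R)-3-{[(tert-butyldimethylsilyl)oxy]methyl}-2-(4-hydroxy-3,5-dimethoxyphenyl)-7-methoxy-2,3-dihydro-1-benzofuran-5-carboxylate, via p-quinone methide 21 (not isolated)
Conditions: graphite anode, Pt cathode, undivided cell, constant current (about 2.2 F/mol), 2,6-lutidine, LiClO4 (0.1 M), CH2Cl2/HFIP 4:1, 0 °C
Reagents that add atoms: none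
Why: Anodic oxidation takes one electron and the OH proton (passed to 2,6-lutidine) from the ring C phenol, and a second electron together with a C2–H proton then gives p-quinone methide 21, whose exocyclic carbon C2 is attacked by the C7a phenol oxygen. The closest known reaction type is the oxidative (anodic, Ag2O or DDQ) conversion of 4-alkyl-2,6-dimethoxyphenols into p-quinone methides with intramolecular capture by a phenol, as in the last stage of phenylcoumaran formation from coniferyl-type radicals. Ring B closes by a 5-exo-trig oxa-1,6-conjugate addition that restores the aromaticity of ring C. The new C2 stereocentre is controlled by the existing C3 centre, because the aryl group takes the face of the forming ring opposite the CH2OTBS group, and since the addition is reversible through 21 the trans (2S,3R) isomer should also be the equilibrium product. The step needs oxidation of ring C in preference to ring A, which the para CO2Me group on the ring A phenol secures by raising its oxidation potential, while the two ortho methoxy groups of ring C block radical coupling so that loss of the benzylic proton is the only outlet. HFIP stabilises the cationic intermediates and is reduced to H2 at the cathode, so the cell can stay undivided, and C3, which takes no part in the redox event, should remain intact.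

Step 15
Reactants: 22 methyl (2S,3R)-3-{[(tert-butyldimethylsilyl)oxy]methyl}-2-(4-hydroxy-3,5-dimethoxyphenyl)-7-methoxy-2,3-dihydro-1-benzofuran-5-carboxylate
Product: 23 methyl (2S,3R)-3-{[(tert-butyldimethylsilyl)oxy]methyl}-2-{4-[(tert-butyldimethylsilyl)oxy]-3,5-dimethoxyphenyl}-7-methoxy-2,3-dihydro-1-benzofuran-5-carboxylate
Conditions: TBSCl, imidazole, DMAP (cat), DMF, rt
Reagents that add atoms: tert-butyldimethylsilyl chloride, CC(C)(C)[Si](C)(C)Cl
Why: Silylation of the remaining phenol, so that ring C can no longer be oxidised or ionised to a quinone methide during the redox steps that follow.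

Step 16
Reactants: 23 methyl (2S,3R)-3-{[(tert-butyldimethylsilyl)oxy]methyl}-2-{4-[(tert-butyldimethylsilyl)oxy]-3,5-dimethoxyphenyl}-7-methoxy-2,3-dihydro-1-benzofuran-5-carboxylate
Product: 24 [(2S,3R)-3-{[(tert-butyldimethylsilyl)oxy]methyl}-2-{4-[(tert-butyldimethylsilyl)oxy]-3,5-dimethoxyphenyl}-7-methoxy-2,3-dihydro-1-benzofuran-5-yl]methanol
Conditions: iBu2AlH, CH2Cl2, −78 to 0 °C; aqueous potassium sodium tartrate
Reagents that add atoms: none
Why: Reduction of the aryl methyl ester to the benzylic alcohol with iBu2AlH, to which the silyl ethers and the benzylic aryl ether of ring B are inert.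

Step 17
Reactants: 24 [(2S,3R)-3-{[(tert-butyldimethylsilyl)oxy]methyl}-2-{4-[(tert-butyldimethylsilyl)oxy]-3,5-dimethoxyphenyl}-7-methoxy-2,3-dihydro-1-benzofuran-5-yl]methanol
Product: 25 (2S,3R)-3-{[(tert-butyldimethylsilyl)oxy]methyl}-2-{4-[(tert-butyldimethylsilyl)oxy]-3,5-dimethoxyphenyl}-7-methoxy-2,3-dihydro-1-benzofuran-5-carbaldehyde
Conditions: activated MnO2, CH2Cl2, rt
Reagents that add atoms: none
Why: Selective oxidation of a benzylic alcohol to the aldehyde with MnO2, which does not over-oxidise and does not affect silyl ethers.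

Step 18
Reactants: 25 (2S,3R)-3-{[(tert-butyldimethylsilyl)oxy]methyl}-2-{4-[(tert-butyldimethylsilyl)oxy]-3,5-dimethoxyphenyl}-7-methoxy-2,3-dihydro-1-benzofuran-5-carbaldehyde
Product: 26 ethyl (2E)-3-[(2S,3R)-3-{[(tert-butyldimethylsilyl)oxy]methyl}-2-{4-[(tert-butyldimethylsilyl)oxy]-3,5-dimethoxyphenyl}-7-methoxy-2,3-dihydro-1-benzofuran-5-yl]prop-2-enoate
Conditions: (EtO)2P(O)CH2CO2Et, NaH, THF, 0 °C to rt
Reagents that add atoms: triethyl phosphonoacetate, CCOC(=O)CP(=O)(OCC)OCC
Why: Horner–Wadsworth–Emmons olefination with a stabilised phosphonate anion, which should give the E enoate, on an aldehyde that has no α-hydrogen.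

Step 19
Reactants: 26 ethyl (2E)-3-[(2S,3R)-3-{[(tert-butyldimethylsilyl)oxy]methyl}-2-{4-[(tert-butyldimethylsilyl)oxy]-3,5-dimethoxyphenyl}-7-methoxy-2,3-dihydro-1-benzofuran-5-yl]prop-2-enoate
Product: 27 (2E)-3-[(2S,3R)-3-{[(tert-butyldimethylsilyl)oxy]methyl}-2-{4-[(tert-butyldimethylsilyl)oxy]-3,5-dimethoxyphenyl}-7-methoxy-2,3-dihydro-1-benzofuran-5-yl]prop-2-en-1-ol
Conditions: iBu2AlH, CH2Cl2, −78 °C; aqueous potassium sodium tartrate
Reagents that add atoms: none
Why: 1,2-Reduction of the conjugated ester to the allylic alcohol with iBu2AlH at −78 °C, which leaves the alkene geometry unchanged.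

Step 20
Reactants: 27 (2E)-3-[(2S,3R)-3-{[(tert-butyldimethylsilyl)oxy]methyl}-2-{4-[(tert-butyldimethylsilyl)oxy]-3,5-dimethoxyphenyl}-7-methoxy-2,3-dihydro-1-benzofuran-5-yl]prop-2-en-1-ol
Product: 28 (2E)-3-[(2S,3R)-2-(4-hydroxy-3,5-dimethoxyphenyl)-3-(hydroxymethyl)-7-methoxy-2,3-dihydro-1-benzofuran-5-yl]prop-2-en-1-ol
Conditions: Bu4NF, AcOH, THF, 0 °C to rt
Reagents that add atoms: none
Why: Fluoride cleavage of the aryl and the alkyl silyl ether, buffered with acetic acid so that the liberated ring C phenol stays protonated, ring B is not opened through the quinone methide, and C2 and C3 stay as set.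

**Compound list**

1 | syringaldehyde | COc1cc(C=O)cc(OC)c1O | starting material
2 | 4-(benzyloxy)-3,5-dimethoxybenzaldehyde | COc1cc(C=O)cc(OC)c1OCc1ccccc1 | intermediate
3 | [4-(benzyloxy)-3,5-dimethoxyphenyl]methanol | COc1cc(CO)cc(OC)c1OCc1ccccc1 | intermediate
4 | 4-(benzyloxy)-3,5-dimethoxybenzyl bromide | COc1cc(CBr)cc(OC)c1OCc1ccccc1 | intermediate
5 | methyl vanillate | COC(=O)c1ccc(O)c(OC)c1 | starting material
6 | methyl 4-(allyloxy)-3-methoxybenzoate | COC(=O)c1ccc(OCC=C)c(OC)c1 | intermediate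
7 | ortho-dienone, methyl 3-allyl-5-methoxy-4-oxocyclohexa-1,5-diene-1-carboxylate (racemic) | COC(=O)C1=CC(CC=C)C(=O)C(OC)=C1 | intermediate (not isolated)
8 | methyl 3-allyl-4-hydroxy-5-methoxybenzoate | COC(=O)c1cc(CC=C)c(O)c(OC)c1 | intermediate
9 | methyl 3-allyl-4-(benzyloxy)-5-methoxybenzoate | COC(=O)c1cc(CC=C)c(OCc2ccccc2)c(OC)c1 | intermediate
10 | secondary ozonide, methyl 4-(benzyloxy)-3-methoxy-5-(1,2,4-trioxolan-3-ylmethyl)benzoate | COC(=O)c1cc(CC2OCOO2)c(OCc2ccccc2)c(OC)c1 | intermediate (not isolated)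
11 | methyl 4-(benzyloxy)-3-methoxy-5-(2-oxoethyl)benzoate | COC(=O)c1cc(CC=O)c(OCc2ccccc2)c(OC)c1 | intermediate
12 | 2-[2-(benzyloxy)-3-methoxy-5-(methoxycarbonyl)phenyl]acetic acid | COC(=O)c1cc(CC(=O)O)c(OCc2ccccc2)c(OC)c1 | intermediate
13 | (R)-4-benzyl-2-oxazolidinone | O=C1N[C@H](Cc2ccccc2)CO1 | starting material
14 | mixed pivalic anhydride of acid 12 | COC(=O)c1cc(CC(=O)OC(=O)C(C)(C)C)c(OCc2ccccc2)c(OC)c1 | intermediate (not isolated)
15 | (4R)-4-benzyl-3-{2-[2-(benzyloxy)-3-methoxy-5-(methoxycarbonyl)phenyl]acetyl}-1,3-oxazolidin-2-one | COC(=O)c1cc(CC(=O)N2[C@H](Cc3ccccc3)COC2=O)c(OCc2ccccc2)c(OC)c1 | intermediate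
16 | sodium Z-enolate of imide 15 | COC(=O)c1cc(/C=C(\[O-])N2[C@H](Cc3ccccc3)COC2=O)c(OCc2ccccc2)c(OC)c1.[Na+] | intermediate (not isolated)
17 | (4R)-4-benzyl-3-{(2R)-2-[2-(benzyloxy)-3-methoxy-5-(methoxycarbonyl)phenyl]-3-[4-(benzyloxy)-3,5-dimethoxyphenyl]propanoyl}-1,3-oxazolidin-2-one | COc1cc(C[C@@H](C(=O)N2[C@H](Cc3ccccc3)COC2=O)c2cc(C(=O)OC)cc(OC)c2OCc2ccccc2)cc(OC)c1OCc1ccccc1 | intermediate
18 | methyl 4-(benzyloxy)-3-{(2R)-1-[4-(benzyloxy)-3,5-dimethoxyphenyl]-3-hydroxypropan-2-yl}-5-methoxybenzoate | COc1cc(C[C@@H](CO)c2cc(C(=O)OC)cc(OC)c2OCc2ccccc2)cc(OC)c1OCc1ccccc1 | intermediate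
19 | methyl 4-(benzyloxy)-3-{(2R)-1-[4-(benzyloxy)-3,5-dimethoxyphenyl]-3-[(tert-butyldimethylsilyl)oxy]propan-2-yl}-5-methoxybenzoate | COc1cc(C[C@@H](CO[Si](C)(C)C(C)(C)C)c2cc(C(=O)OC)cc(OC)c2OCc2ccccc2)cc(OC)c1OCc1ccccc1 | intermediate
20 | methyl 3-{(2R)-1-[(tert-butyldimethylsilyl)oxy]-3-(4-hydroxy-3,5-dimethoxyphenyl)propan-2-yl}-4-hydroxy-5-methoxybenzoate | COc1cc(C[C@@H](CO[Si](C)(C)C(C)(C)C)c2cc(C(=O)OC)cc(OC)c2O)cc(OC)c1O | intermediate
21 | p-quinone methide, methyl 3-{(2R)-1-[(tert-butyldimethylsilyl)oxy]-3-(3,5-dimethoxy-4-oxocyclohexa-2,5-dien-1-ylidene)propan-2-yl}-4-hydroxy-5-methoxybenzoate | COC1=CC(=C[C@@H](CO[Si](C)(C)C(C)(C)C)c2cc(C(=O)OC)cc(OC)c2O)C=C(OC)C1=O | intermediate (not isolated)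
22 | methyl (2S,3R)-3-{[(tert-butyldimethylsilyl)oxy]methyl}-2-(4-hydroxy-3,5-dimethoxyphenyl)-7-methoxy-2,3-dihydro-1-benzofuran-5-carboxylate | COc1cc([C@H]2Oc3c(OC)cc(C(=O)OC)cc3[C@@H]2CO[Si](C)(C)C(C)(C)C)cc(OC)c1O | intermediate
23 | methyl (2S,3R)-3-{[(tert-butyldimethylsilyl)oxy]methyl}-2-{4-[(tert-butyldimethylsilyl)oxy]-3,5-dimethoxyphenyl}-7-methoxy-2,3-dihydro-1-benzofuran-5-carboxylate | COc1cc([C@H]2Oc3c(OC)cc(C(=O)OC)cc3[C@@H]2CO[Si](C)(C)C(C)(C)C)cc(OC)c1O[Si](C)(C)C(C)(C)C | intermediate
24 | [(2S,3R)-3-{[(tert-butyldimethylsilyl)oxy]methyl}-2-{4-[(tert-butyldimethylsilyl)oxy]-3,5-dimethoxyphenyl}-7-methoxy-2,3-dihydro-1-benzofuran-5-yl]methanol | COc1cc([C@H]2Oc3c(OC)cc(CO)cc3[C@@H]2CO[Si](C)(C)C(C)(C)C)cc(OC)c1O[Si](C)(C)C(C)(C)C | intermediate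
25 | (2S,3R)-3-{[(tert-butyldimethylsilyl)oxy]methyl}-2-{4-[(tert-butyldimethylsilyl)oxy]-3,5-dimethoxyphenyl}-7-methoxy-2,3-dihydro-1-benzofuran-5-carbaldehyde | COc1cc([C@H]2Oc3c(OC)cc(C=O)cc3[C@@H]2CO[Si](C)(C)C(C)(C)C)cc(OC)c1O[Si](C)(C)C(C)(C)C | intermediate
26 | ethyl (2E)-3-[(2S,3R)-3-{[(tert-butyldimethylsilyl)oxy]methyl}-2-{4-[(tert-butyldimethylsilyl)oxy]-3,5-dimethoxyphenyl}-7-methoxy-2,3-dihydro-1-benzofuran-5-yl]prop-2-enoate | COc1cc([C@H]2Oc3c(OC)cc(/C=C/C(=O)OCC)cc3[C@@H]2CO[Si](C)(C)C(C)(C)C)cc(OC)c1O[Si](C)(C)C(C)(C)C | intermediate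
27 | (2E)-3-[(2S,3R)-3-{[(tert-butyldimethylsilyl)oxy]methyl}-2-{4-[(tert-butyldimethylsilyl)oxy]-3,5-dimethoxyphenyl}-7-methoxy-2,3-dihydro-1-benzofuran-5-yl]prop-2-en-1-ol | COc1cc([C@H]2Oc3c(OC)cc(/C=C/CO)cc3[C@@H]2CO[Si](C)(C)C(C)(C)C)cc(OC)c1O[Si](C)(C)C(C)(C)C | intermediate
28 | (2E)-3-[(2S,3R)-2-(4-hydroxy-3,5-dimethoxyphenyl)-3-(hydroxymethyl)-7-methoxy-2,3-dihydro-1-benzofuran-5-yl]prop-2-en-1-ol | COc1cc([C@H]2Oc3c(OC)cc(/C=C/CO)cc3[C@@H]2CO)cc(OC)c1O | target

**Step count and risks**

Total step count: 20 (3 steps to bromide 4, 17 in the main line).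
Longest linear sequence: 17 steps, from methyl vanillate 5 to target 28 (steps 4 to 20).

Steps most likely to fail:

1. Step 14 (key step). What may go wrong:
- further oxidation of the product, which is still a syringyl phenol, leading on to the aromatic benzofuran;
- loss of the C3 proton from quinone methide 21 (tautomerisation to a stilbene), which would erase the stereocentre;
- competing oxidation of the ring A phenol;
- incomplete trans selectivity.

The fallback reaches the same benzylic electrophile without an oxidation, by carrying a hydroxyl on C2 from the outset. It sets out from acid 12 and aldehyde 2 and comes back to the route at compound 22. Acid 12 is coupled through anhydride 14 with (S)-4-benzyl-2-oxazolidinone (the commercially available antipode of 13) to give the antipodal acyl oxazolidinone F1. The S auxiliary is needed here because the boron aldol uses the enolate face opposite to that of the chelated alkylation. Enolisation with Bu2BOTf and iPr2NEt in CH2Cl2 at −78 °C and addition of aldehyde 2 should give the Evans syn-aldol adduct F2. LiBH4 with MeOH in THF at 0 °C should give the 1,3-diol F3, TBSCl and imidazole at 0 °C should silylate only the primary hydroxyl to give the silyl ether F4, and brief hydrogenolysis (H2, 10% Pd/C, EtOAc) should free both phenols to give the benzylic alcohol bisphenol F5. Catalytic TsOH in CH2Cl2 at 0 °C ionises the benzylic alcohol para to the ring C phenol, the ring A phenol closes ring B, and equilibration through the benzylic cation should deliver the trans isomer 22, from which step 15 follows.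

2. Step 10. What may go wrong:
- incomplete facial selectivity or epimerisation of the acidic α-aryl centre;
- decomposition of the labile electron-rich bromide 4 before the enolate captures it;
- fragmentation of the enolate to a ketene.

The fallback sets the C3 stereocentre by catalytic asymmetric hydrogenation. It sets out from acid 12 and aldehyde 2 and comes back at compound 18. Perkin condensation (Ac2O, Et3N, 110 °C) should give the E-configured 2,3-diarylacrylic acid F6, with the two aryl groups cis. Activation with isobutyl chloroformate and N-methylmorpholine in THF at −15 °C gives the mixed carbonic anhydride F7, which NaBH4 reduces in the same flask to the allylic alcohol F8 without touching the aryl methyl ester. Hydrogenation of F8 with a cationic iridium phosphine-oxazoline catalyst, [Ir(cod)(tBu-PHOX)]BArF (ligand antipode chosen in a short screen to deliver the R configuration), under H2 (50 bar) in CH2Cl2 should give alcohol 18, from which step 12 follows; the benzyl ethers are stable to this homogeneous catalyst.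

3. Step 11. What may go wrong:
- slow hydride delivery to the hindered exocyclic carbonyl, so that ring-opening attack on the oxazolidinone carbonyl or reduction of the benzoate competes;
- base-induced epimerisation of the α-aryl centre.

The fallback separates cleavage from reduction. It sets out from imide 17 and comes back at compound 18. LiOH and H2O2 in THF/H2O at 0 °C (hydroperoxide attacks the exocyclic carbonyl selectively) should give the R-configured diarylpropanoic acid F9 and release the auxiliary. BH3·SMe2 in THF at 0 °C then reduces the carboxylic acid in preference to the methyl ester and should give alcohol 18.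

**Further compounds**

F1 | step 14 | (4S)-4-benzyl-3-{2-[2-(benzyloxy)-3-methoxy-5-(methoxycarbonyl)phenyl]acetyl}-1,3-oxazolidin-2-one | COC(=O)c1cc(CC(=O)N2[C@@H](Cc3ccccc3)COC2=O)c(OCc2ccccc2)c(OC)c1
F2 | step 14 | (4S)-4-benzyl-3-{(2S,3S)-2-[2-(benzyloxy)-3-methoxy-5-(methoxycarbonyl)phenyl]-3-[4-(benzyloxy)-3,5-dimethoxyphenyl]-3-hydroxypropanoyl}-1,3-oxazolidin-2-one | COc1cc([C@@H](O)[C@@H](C(=O)N2[C@@H](Cc3ccccc3)COC2=O)c2cc(C(=O)OC)cc(OC)c2OCc2ccccc2)cc(OC)c1OCc1ccccc1
F3 | step 14 | methyl 4-(benzyloxy)-3-{(1S,2R)-1-[4-(benzyloxy)-3,5-dimethoxyphenyl]-1,3-dihydroxypropan-2-yl}-5-methoxybenzoate | COc1cc([C@@H](O)[C@@H](CO)c2cc(C(=O)OC)cc(OC)c2OCc2ccccc2)cc(OC)c1OCc1ccccc1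
F4 | step 14 | methyl 4-(benzyloxy)-3-{(1S,2R)-1-[4-(benzyloxy)-3,5-dimethoxyphenyl]-3-[(tert-butyldimethylsilyl)oxy]-1-hydroxypropan-2-yl}-5-methoxybenzoate | COc1cc([C@@H](O)[C@@H](CO[Si](C)(C)C(C)(C)C)c2cc(C(=O)OC)cc(OC)c2OCc2ccccc2)cc(OC)c1OCc1ccccc1
F5 | step 14 | methyl 3-{(1S,2R)-3-[(tert-butyldimethylsilyl)oxy]-1-hydroxy-1-(4-hydroxy-3,5-dimethoxyphenyl)propan-2-yl}-4-hydroxy-5-methoxybenzoate | COc1cc([C@@H](O)[C@@H](CO[Si](C)(C)C(C)(C)C)c2cc(C(=O)OC)cc(OC)c2O)cc(OC)c1O
F6 | step 10 | (2E)-2-[2-(benzyloxy)-3-methoxy-5-(methoxycarbonyl)phenyl]-3-[4-(benzyloxy)-3,5-dimethoxyphenyl]prop-2-enoic acid | OC(=O)/C(=C/c1cc(OC)c(OCc2ccccc2)c(OC)c1)c1cc(C(=O)OC)cc(OC)c1OCc1ccccc1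
F7 | step 10 | isobutyl mixed carbonic anhydride of acid F6 | CC(C)COC(=O)OC(=O)/C(=C/c1cc(OC)c(OCc2ccccc2)c(OC)c1)c1cc(C(=O)OC)cc(OC)c1OCc1ccccc1
F8 | step 10 | methyl 4-(benzyloxy)-3-{(1E)-1-[4-(benzyloxy)-3,5-dimethoxyphenyl]-3-hydroxyprop-1-en-2-yl}-5-methoxybenzoate | OC/C(=C/c1cc(OC)c(OCc2ccccc2)c(OC)c1)c1cc(C(=O)OC)cc(OC)c1OCc1ccccc1
F9 | step 11 | (2R)-2-[2-(benzyloxy)-3-methoxy-5-(methoxycarbonyl)phenyl]-3-[4-(benzyloxy)-3,5-dimethoxyphenyl]propanoic acid | COc1cc(C[C@@H](C(=O)O)c2cc(C(=O)OC)cc(OC)c2OCc2ccccc2)cc(OC)c1OCc1ccccc1
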